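**Plan**
1. Retrosynthetic cuts, in order: the benzyl ether on O9; the C6a–C6b bond of the furan ring (double C–H coupling); the C11a–O11 aryl ether bond, so that ring D arrives as 3-(benzyloxy)phenol; the lactone carbonyl C6 (from diethyl carbonate); last, the aryl–CH2 and O–CMe2 bonds of the dimethylchroman ring, leading back to 2',6'-dihydroxy-4'-methoxyacetophenone and isoprene.
2. Forward order of rings: the chroman ring on ring A first, then the pyranone (lactone) ring, then ring D is attached through oxygen and the furan ring is closed last.
3. Enabling feature: ring A is a phloroglucinol ring whose chroman oxygen (on C1) and benzylic carbon (on C2) sit on neighbouring ring atoms. In the acetophenone the pairs O2'/C3' and O6'/C5' are symmetry-equivalent and C1' is blocked by the acetyl carbon that becomes C11a. One phenol-plus-diene annulation can therefore give only one constitution, fixes the whole substitution pattern of ring A, and leaves free exactly the OH needed for the lactone.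
4. Stereochemistry: the target has no stereocentre and no stereogenic double bond, so nothing has to be controlled.

Key step: step 1

Remark: locants such as C1, C2, C6a, C6b, C9, C11a and O11 follow the usual coumestan (6H-benzofuro[3,2-c]chromen-6-one) numbering; compounds 1, 2 and 8 are taken as purchased.

**Step 1**
Reactants: 1 2',6'-dihydroxy-4'-methoxyacetophenone; 2 isoprene (2-methylbuta-1,3-diene)
Product: 4 1-(7-hydroxy-5-methoxy-2,2-dimethylchroman-8-yl)ethan-1-one, via ortho-prenyl phenol 3 (not isolated)
Conditions: isoprene (1.1 equiv, slow addition), Amberlyst 15 (dry sulfonic acid resin), THF–heptane, 65 °C, sealed vessel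
Reagents that add atoms: none
Why: The sulfonic acid resin protonates isoprene at C1 to the 1,1-dimethylallyl cation, ring carbon C3' of 1 captures its unhindered primary end (Friedel–Crafts alkylation to 3), and protonation of the trisubstituted alkene of 3 gives a tertiary cation that the neighbouring 2'-OH traps, so the aryl–CH2 bond and the O–CMe2 bond form in one flask with every atom of both partners kept. The closest known reaction type is the acid-catalysed chroman annulation of phenols and hydroxyacetophenones with isoprene (Friedel–Crafts alkylation followed by hydroalkoxylation, as in tocopherol-type chroman syntheses). The one ring that closes does so in the 6-endo-trig mode with Markovnikov orientation, because the charge sits on the tertiary carbon. No stereocentre is formed, so no facial control is needed. The step needs site selectivity, which the substrate secures: C1' is blocked by the acetyl group, the pairs O2'/C3' and O6'/C5' are equivalent by the twofold symmetry through C1' and C4', and a prenyl group flanked by OMe and OH can close only onto OH. It also needs to stop after one annulation, which is served by keeping isoprene as the limiting reagent and by the hydrogen bond that ties the remaining OH of 4 to the acetyl carbonyl.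

**Step 2**
Reactants: 4 1-(7-hydroxy-5-methoxy-2,2-dimethylchroman-8-yl)ethan-1-one
Product: 6 10-hydroxy-5-methoxy-2,2-dimethyl-3,4-dihydro-2H,8H-pyrano[2,3-f]chromen-8-one (the 4-hydroxycoumarin), via beta-keto ester 5 (not isolated)
Conditions: NaH (4 equiv), (EtO)2CO (excess), toluene, 110 °C; then aq. HCl
Reagents that add atoms: diethyl carbonate, CCOC(=O)OCC
Why: Claisen-type C-acylation of the methyl ketone enolate by diethyl carbonate followed by lactonisation of the ortho phenoxide onto the new ester is the standard 4-hydroxycoumarin synthesis from ortho-hydroxyacetophenones, and the chroman and methyl ether are inert to NaH.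

**Step 3**
Reactants: 6 10-hydroxy-5-methoxy-2,2-dimethyl-3,4-dihydro-2H,8H-pyrano[2,3-f]chromen-8-one
Product: 7 10-chloro-5-methoxy-2,2-dimethyl-3,4-dihydro-2H,8H-pyrano[2,3-f]chromen-8-one
Conditions: POCl3 (4 equiv), BnEt3NCl (additive), MeCN, 40 °C then reflux; ice-water quench
Reagents that add atoms: phosphoryl chloride, O=P(Cl)(Cl)Cl
Why: Deoxychlorination of the vinylogous carboxylic acid OH by POCl3 is the standard conversion of 4-hydroxycoumarins into 4-chlorocoumarins, and the aryl methyl ether and the chroman ether tolerate it.

**Step 4**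
Reactants: 7 10-chloro-5-methoxy-2,2-dimethyl-3,4-dihydro-2H,8H-pyrano[2,3-f]chromen-8-one; 8 3-(benzyloxy)phenol
Product: 9 10-[3-(benzyloxy)phenoxy]-5-methoxy-2,2-dimethyl-3,4-dihydro-2H,8H-pyrano[2,3-f]chromen-8-one
Conditions: K2CO3 (2 equiv), DMF, 80 °C
Reagents that add atoms: none
Why: Addition–elimination (SNAr-type vinylogous acyl substitution) of the phenoxide at the chlorine-bearing carbon, which is activated by the lactone carbonyl, is the usual route to 4-aryloxycoumarins.

**Step 5**
Reactants: 9 10-[3-(benzyloxy)phenoxy]-5-methoxy-2,2-dimethyl-3,4-dihydro-2H,8H-pyrano[2,3-f]chromen-8-one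
Product: 10 9-O-benzyl ether of the target (9-benzyloxy-3-methoxycoumestan carrying the 2,2-dimethyldihydropyran ring fused through O on C1 and CH2 on C2)
Conditions: Pd(OAc)2 (10 mol%), AgOAc (2.2 equiv), PivOH, 120 °C
Reagents that add atoms: none
Why: Intramolecular cross-dehydrogenative (double C–H) coupling of a 4-aryloxycoumarin, in which divalent palladium metalates the coumarin C–H next to the lactone carbonyl and, by concerted metalation–deprotonation, the less hindered aryloxy C–H para to the benzyloxy group, reductive elimination closes the furan ring and AgOAc returns zerovalent palladium to the divalent state.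

**Step 6**
Reactants: 10 9-O-benzyl ether of the target
Product: 11 target CNP0304440.0 (9-hydroxy-3-methoxycoumestan with the 2,2-dimethyldihydropyran ring fused through O on C1 and CH2 on C2)
Conditions: H2 (1 atm), Pd/C (10 wt% palladium on carbon), THF–MeOH, rt
Reagents that add atoms: none
Why: Hydrogenolysis of the benzyl aryl ether over Pd/C should leave the aromatic coumestan core, the lactone, the methyl ether and the saturated chroman untouched at 1 atm and room temperature.

**Compound list**
1 | 2',6'-dihydroxy-4'-methoxyacetophenone (1-(2,6-dihydroxy-4-methoxyphenyl)ethan-1-one) | CC(=O)c1c(O)cc(OC)cc1O | starting material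
2 | isoprene (2-methylbuta-1,3-diene) | C=CC(C)=C | starting material
3 | 1-[2,6-dihydroxy-4-methoxy-3-(3-methylbut-2-en-1-yl)phenyl]ethan-1-one (ortho-prenyl phenol; not isolated) | CC(=O)c1c(O)cc(OC)c(CC=C(C)C)c1O | intermediate
4 | 1-(7-hydroxy-5-methoxy-2,2-dimethylchroman-8-yl)ethan-1-one | CC(=O)c1c(O)cc(OC)c2CCC(C)(C)Oc12 | intermediate
5 | ethyl 3-(7-hydroxy-5-methoxy-2,2-dimethylchroman-8-yl)-3-oxopropanoate (beta-keto ester; not isolated) | CCOC(=O)CC(=O)c1c(O)cc(OC)c2CCC(C)(C)Oc12 | intermediate
6 | 10-hydroxy-5-methoxy-2,2-dimethyl-3,4-dihydro-2H,8H-pyrano[2,3-f]chromen-8-one | COc1cc2oc(=O)cc(O)c2c2OC(C)(C)CCc12 | intermediate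
7 | 10-chloro-5-methoxy-2,2-dimethyl-3,4-dihydro-2H,8H-pyrano[2,3-f]chromen-8-one | COc1cc2oc(=O)cc(Cl)c2c2OC(C)(C)CCc12 | intermediate
8 | 3-(benzyloxy)phenol | Oc1cccc(OCc2ccccc2)c1 | starting material
9 | 10-[3-(benzyloxy)phenoxy]-5-methoxy-2,2-dimethyl-3,4-dihydro-2H,8H-pyrano[2,3-f]chromen-8-one | COc1cc2oc(=O)cc(Oc3cccc(OCc4ccccc4)c3)c2c2OC(C)(C)CCc12 | intermediate
10 | 9-O-benzyl ether of the target (9-benzyloxy-3-methoxycoumestan with the 2,2-dimethyldihydropyran ring fused at O on C1 and C2) | COc1cc2oc(=O)c3c4ccc(OCc5ccccc5)cc4oc3c2c2OC(C)(C)CCc12 | intermediate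
11 | CNP0304440.0 (9-hydroxy-3-methoxycoumestan with the 2,2-dimethyldihydropyran ring fused at O on C1 and C2) | COc1cc2oc(=O)c3c4ccc(O)cc4oc3c2c2c1CCC(C)(C)O2 | target

**Step count and risks**
Total step count: 6. Longest linear sequence: 6 steps (from 1; compounds 2 and 8 are purchased).

Steps most likely to fail:

- **Step 1 (key step).** A second isoprene unit may add at C6 of the product, the reaction may stall at the open-chain prenyl phenol, and the diene may oligomerise under acid. Fallback, without carbocations: from 1, condensation with 3-methylbut-2-enal (CC(C)=CC=O) under ethylenediammonium diacetate catalysis in refluxing toluene should proceed by ortho C–C bond formation, dehydration to the ortho-quinone methide and oxa-6π electrocyclisation. This should give 1-(7-hydroxy-5-methoxy-2,2-dimethyl-2H-chromen-8-yl)ethan-1-one F1. Hydrogenation of its ring double bond (H2, Pd/C, EtOAc, rt) returns to the route at 4.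

- **Step 5.** Site selectivity between the two ortho C–H bonds of the aryloxy ring may be poor, and the oxidative cycle may stall through deposition of palladium metal. Fallback, with the ring D junction fixed by a halogen and no oxidant: from 7, substitution with purchased 5-(benzyloxy)-2-bromophenol (Oc1cc(OCc2ccccc2)ccc1Br; K2CO3, DMF, 80 °C) should give 10-[5-(benzyloxy)-2-bromophenoxy]-5-methoxy-2,2-dimethyl-3,4-dihydro-2H,8H-pyrano[2,3-f]chromen-8-one F2. Intramolecular direct arylation of the coumarin C–H (Pd(OAc)2, PCy3·HBF4, K2CO3, DMA, 120 °C; zerovalent palladium inserts into the C–Br bond) then closes the furan ring and returns to the route at 10.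

- **Step 4.** Addition–elimination at the carbon flanked by the peri chroman oxygen may be slow, with lactone opening by phenoxide competing. Fallback, forming the hindered aryl ether bond intramolecularly: 1-(benzyloxy)-3-(diacetoxyiodo)benzene F3 is made from purchased 1-(benzyloxy)-3-iodobenzene with NaBO3·4H2O in AcOH. From 6, reaction with F3 (Na2CO3, aqueous MeOH, rt) should give the iodonium ylide 9-{[3-(benzyloxy)phenyl]iodonio}-5-methoxy-2,2-dimethyl-8-oxo-3,4-dihydro-2H,8H-pyrano[2,3-f]chromen-10-olate F4. Heating in DMF at 100 °C should move the aryl group from trivalent iodine to oxygen and give 10-[3-(benzyloxy)phenoxy]-9-iodo-5-methoxy-2,2-dimethyl-3,4-dihydro-2H,8H-pyrano[2,3-f]chromen-8-one F5. Palladium-catalysed cyclisation onto the aryloxy ring (Pd(OAc)2, PPh3, K2CO3, DMF, 110 °C) returns to the route at 10.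

**Further compounds**
F1 | step 1 | 1-(7-hydroxy-5-methoxy-2,2-dimethyl-2H-chromen-8-yl)ethan-1-one | CC(=O)c1c(O)cc(OC)c2C=CC(C)(C)Oc12
F2 | step 5 | 10-[5-(benzyloxy)-2-bromophenoxy]-5-methoxy-2,2-dimethyl-3,4-dihydro-2H,8H-pyrano[2,3-f]chromen-8-one | COc1cc2oc(=O)cc(Oc3cc(OCc4ccccc4)ccc3Br)c2c2OC(C)(C)CCc12
F3 | step 4 | 1-(benzyloxy)-3-(diacetoxyiodo)benzene | CC(=O)OI(OC(C)=O)c1cccc(OCc2ccccc2)c1
F4 | step 4 | 9-{[3-(benzyloxy)phenyl]iodonio}-5-methoxy-2,2-dimethyl-8-oxo-3,4-dihydro-2H,8H-pyrano[2,3-f]chromen-10-olate | COc1cc2oc(=O)c([I+]c3cccc(OCc4ccccc4)c3)c([O-])c2c2OC(C)(C)CCc12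
F5 | step 4 | 10-[3-(benzyloxy)phenoxy]-9-iodo-5-methoxy-2,2-dimethyl-3,4-dihydro-2H,8H-pyrano[2,3-f]chromen-8-one | COc1cc2oc(=O)c(I)c(Oc3cccc(OCc4ccccc4)c3)c2c2OC(C)(C)CCc12
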